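**Retrosynthetic overview**
- The C7=C8 bond is cut last: a Wittig reaction joins a bridged bicyclic lactol (a masked cis-3-hydroxy-α-cyclocitral) to a C20 hydroxy-polyenyl phosphonium salt, with no protecting groups.
- The lactol comes from a bridged lactone made by one dearomative [4+2] cycloaddition of 4-methyl-2-pyranone with isobutylene. This is the only ring-forming step: it builds the carbocycle, the gem-dimethyl carbon and both stereocentres (the two bridgeheads, cis by construction). The lactone bridge is opened again in the last step.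
- The C20 salt comes from the centrosymmetric C20 diol by reaction at one end only; the diol comes from the C10 dialdehyde and two C5 phosphonate units.
- The C10 dialdehyde comes from furan by oxidative ring opening and a twofold Wittig reaction.

Assumption: 4-methyl-2H-pyran-2-one, 2-(triphenylphosphoranylidene)propanal and ethyl (2E)-4-(diethoxyphosphoryl)-2-methylbut-2-enoate are bought; the sense of induction in step 1 is fixed by the choice of ligand antipode.

**Step 1**
Reactants: 1 4-methyl-2H-pyran-2-one; 2 2-methylprop-1-ene (isobutylene)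
Product: 3 (1S,4R)-5,8,8-trimethyl-2-oxabicyclo[2.2.2]oct-5-en-3-one
Conditions: 2 (5 equiv), MeAl[3,3'-bis(triphenylsilyl)-1,1'-binaphthalene-2,2'-diolate] (20 mol%, the enantiomer that delivers the (1S,4R) lactone), toluene, −20 °C to rt, sealed tube, 48 h
Reagents that add atoms: none
Why: Proposed new method: the aluminium Lewis acid binds the lactone carbonyl of 1 and lets nucleophilic 2 add in an asynchronous inverse-electron-demand Diels–Alder reaction (CH2 terminus to electrophilic C6, the developing tertiary cation closing on C3, which puts CMe2 next to the carbonyl-bearing bridgehead), the two stereocentres being the bridgeheads and therefore cis by construction while the binaphtholate pocket selects the face of the flat pyranone; the closest known reactions are Lewis-acid-promoted inverse-demand cycloadditions of 2-pyranones with vinyl ethers that keep the CO2 bridge below 60 °C, binaphthol–titanium ene reactions of isobutylene, and hetero-Diels–Alder reactions catalysed by this same aluminium binaphtholate.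

**Step 2**
Reactants: 3 (1S,4R)-5,8,8-trimethyl-2-oxabicyclo[2.2.2]oct-5-en-3-one
Product: 4 (1S,4R)-5,8,8-trimethyl-2-oxabicyclo[2.2.2]oct-5-en-3-ol (both C3 epimers, in equilibrium with its open hydroxy aldehyde form)
Conditions: i-Bu2AlH (1.1 equiv), CH2Cl2, −78 °C; aq. KNaC4H4O6
Reagents that add atoms: none
Why: Partial lactone reduction by i-Bu2AlH at −78 °C stops at the aluminium hemiacetal and gives the lactol on work-up, and the bridgehead α-carbon cannot enolise, so both stereocentres are untouched.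

**Step 3**
Reactants: 5 furan; 6 2-(triphenylphosphoranylidene)propanal
Product: 10 (2E,4E,6E)-2,7-dimethylocta-2,4,6-trienedial, via cis-butenedial 7 (not isolated), via trans-butenedial 8 (not isolated), via mono-Wittig dienedial 9 (not isolated)
Conditions: N-bromosuccinimide (1.05 equiv), NaHCO3, acetone/H2O 10:1, −15 °C; pyridine, rt; then 6 (2.2 equiv), CH2Cl2, 40 °C; I2 (1 mol%), rt
Reagents that add atoms: water, O (oxygen of 7, 8 and 9 only)
Why: Bromonium-mediated oxidative ring opening of furan (dearomatisation) gives cis-butenedial, pyridine isomerises it to the trans dial, and the twofold Wittig reaction with the formyl-stabilised ylide is E-selective and stops at the dialdehyde because the α-methyl enal product is much less electrophilic, with I2 equilibrating any Z isomer; no stereocentre is formed.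

**Step 4**
Reactants: 10 (2E,4E,6E)-2,7-dimethylocta-2,4,6-trienedial; 11 ethyl (2E)-4-(diethoxyphosphoryl)-2-methylbut-2-enoate
Product: 14 diethyl (2E,4E,6E,8E,10E,12E,14E)-2,6,11,15-tetramethylhexadeca-2,4,6,8,10,12,14-heptaenedioate (diethyl crocetinate), via sodium phosphonate carbanion 12 (not isolated), via C15 aldehyde ester 13 (not isolated)
Conditions: 11 (2.2 equiv), NaH, THF, 0 °C to rt; recrystallise
Reagents that add atoms: sodium hydride, [Na+].[H-] (sodium counter-ion of 12 only)
Why: Twofold Horner–Wadsworth–Emmons olefination of the conjugated dialdehyde by the allylic phosphonate carbanion forms both new disubstituted C=C bonds E-selectively, and the all-E diester crystallises.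

**Step 5**
Reactants: 14 diethyl crocetinate
Product: 15 (2E,4E,6E,8E,10E,12E,14E)-2,6,11,15-tetramethylhexadeca-2,4,6,8,10,12,14-heptaene-1,16-diol
Conditions: i-Bu2AlH (5 equiv), CH2Cl2/THF, −78 to −20 °C; aq. KNaC4H4O6
Reagents that add atoms: none
Why: i-Bu2AlH reduces α,β-unsaturated esters in the 1,2 sense to allylic alcohols without touching the polyene.

**Step 6**
Reactants: 15 the C20 diol
Product: 16 [(2E,4E,6E,8E,10E,12E,14E)-16-hydroxy-2,6,11,15-tetramethylhexadeca-2,4,6,8,10,12,14-heptaen-1-yl]triphenylphosphonium bromide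
Conditions: Ph3P·HBr (1.0 equiv), MeOH/CH2Cl2, 0 °C to rt, dark; unreacted 15 recovered and recycled
Reagents that add atoms: triphenylphosphine hydrobromide, [PH+](c1ccccc1)(c1ccccc1)c1ccccc1.[Br-]
Why: Ph3P·HBr ionises one allylic alcohol to a polyenyl cation that PPh3 traps at the terminal CH2 (as in the making of retinyl phosphonium salts), and one equivalent on the centrosymmetric diol breaks its symmetry statistically to the mono-salt.

**Step 7**
Reactants: 4 the lactol; 16 the C20 hydroxy phosphonium bromide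
Product: 19 (1S,4R)-4-[(1E,3E,5E,7E,9E,11E,13E,15E)-17-hydroxy-3,7,12,16-tetramethylheptadeca-1,3,5,7,9,11,13,15-octaen-1-yl]-3,5,5-trimethylcyclohex-2-en-1-ol, via phosphonium ylide 17 (not isolated), via open hydroxy aldehyde 18 (not isolated)
Conditions: 16 (1.2 equiv), 1,2-epoxybutane (10 equiv), EtOH/CH2Cl2, 50 °C, dark, Ar; then I2 (1 mol%), CH2Cl2, rt; recrystallise
Reagents that add atoms: none
Why: Wittig reaction in which epoxybutane takes up HBr to form the semi-stabilised ylide under near-neutral conditions, so that the aldehyde tautomer of the lactol is olefinated before C6 can epimerise and the 3-hydroxyl is released, the E C7=C8 bond being favoured and secured by I2 equilibration; no stereocentre is formed or broken.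

**Compound list**
1 | 4-methyl-2H-pyran-2-one | CC1=CC(=O)OC=C1 | starting material
2 | 2-methylprop-1-ene (isobutylene) | CC(C)=C | starting material
3 | (1S,4R)-5,8,8-trimethyl-2-oxabicyclo[2.2.2]oct-5-en-3-one | CC1=C[C@@H]2CC(C)(C)[C@H]1C(=O)O2 | intermediate
4 | (1S,4R)-5,8,8-trimethyl-2-oxabicyclo[2.2.2]oct-5-en-3-ol (C3 epimers) | CC1=C[C@@H]2CC(C)(C)[C@H]1C(O)O2 | intermediate
5 | furan | c1ccoc1 | starting material
6 | 2-(triphenylphosphoranylidene)propanal | CC(C=O)=P(c1ccccc1)(c1ccccc1)c1ccccc1 | starting material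
7 | (2Z)-but-2-enedial | O=C/C=C\C=O | intermediate
8 | (2E)-but-2-enedial | O=C/C=C/C=O | intermediate
9 | (2E,4E)-2-methylhexa-2,4-dienedial | O=C/C(C)=C/C=C/C=O | intermediate
10 | (2E,4E,6E)-2,7-dimethylocta-2,4,6-trienedial | O=C/C(C)=C/C=C/C=C(\C)C=O | intermediate
11 | ethyl (2E)-4-(diethoxyphosphoryl)-2-methylbut-2-enoate | CCOC(=O)/C(C)=C/CP(=O)(OCC)OCC | starting material
12 | sodium salt of the C4 carbanion of 11 | CCOC(=O)/C(C)=C/[CH-]P(=O)(OCC)OCC.[Na+] | intermediate
13 | ethyl (2E,4E,6E,8E,10E)-2,6,11-trimethyl-12-oxododeca-2,4,6,8,10-pentaenoate | CCOC(=O)/C(C)=C/C=C/C(C)=C/C=C/C=C(\C)C=O | intermediate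
14 | diethyl (2E,4E,6E,8E,10E,12E,14E)-2,6,11,15-tetramethylhexadeca-2,4,6,8,10,12,14-heptaenedioate | CCOC(=O)/C(C)=C/C=C/C(C)=C/C=C/C=C(C)/C=C/C=C(\C)C(=O)OCC | intermediate
15 | (2E,4E,6E,8E,10E,12E,14E)-2,6,11,15-tetramethylhexadeca-2,4,6,8,10,12,14-heptaene-1,16-diol | OC/C(C)=C/C=C/C(C)=C/C=C/C=C(C)/C=C/C=C(\C)CO | intermediate
16 | [(2E,4E,6E,8E,10E,12E,14E)-16-hydroxy-2,6,11,15-tetramethylhexadeca-2,4,6,8,10,12,14-heptaen-1-yl]triphenylphosphonium bromide | OC/C(C)=C/C=C/C(C)=C/C=C/C=C(C)/C=C/C=C(\C)C[P+](c1ccccc1)(c1ccccc1)c1ccccc1.[Br-] | intermediate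
17 | (2E,4E,6E,8E,10E,12E,14E)-2,6,11,15-tetramethyl-16-(triphenylphosphoranylidene)hexadeca-2,4,6,8,10,12,14-heptaen-1-ol | OC/C(C)=C/C=C/C(C)=C/C=C/C=C(C)/C=C/C=C(\C)C=P(c1ccccc1)(c1ccccc1)c1ccccc1 | intermediate
18 | (1R,4S)-4-hydroxy-2,6,6-trimethylcyclohex-2-ene-1-carbaldehyde | CC1=C[C@@H](O)CC(C)(C)[C@H]1C=O | intermediate
19 | (1S,4R)-4-[(1E,3E,5E,7E,9E,11E,13E,15E)-17-hydroxy-3,7,12,16-tetramethylheptadeca-1,3,5,7,9,11,13,15-octaen-1-yl]-3,5,5-trimethylcyclohex-2-en-1-ol, that is (3S,6R)-8'-apo-ε-carotene-3,8'-diol | CC1=C[C@@H](O)CC(C)(C)[C@H]1/C=C/C(C)=C/C=C/C(C)=C/C=C/C=C(C)/C=C/C=C(\C)CO | target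

**Totals**
Total step count: 7. Longest linear sequence: 5 steps (steps 3, 4, 5, 6, 7, from furan).

**Steps most likely to fail, with fallbacks**

Step 1 is unprecedented for this pair of partners; it may not turn over, may give an ene-type adduct instead, or may give low enantiomeric excess. The fallback sets out from 1 and 2 and comes back at 4. The cycloaddition is run without any catalyst in neat 2 at 12 kbar and 50 °C, which gives the racemic lactone F1. i-Bu2AlH at −78 °C gives the racemic lactol F2. Kinetic resolution with a lipase and vinyl acetate in t-BuOMe (enzyme chosen by screening for this preference) acetylates the (1R,4S)-enantiomer to the lactol acetate F3, which is removed on silica, and the unreacted (1S,4R)-lactol 4 is carried on.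

Step 6 can give bis-salt, regioisomeric phosphonium salts or acid-induced polyene scrambling. The fallback sets out from 15 and comes back at 19. The mono-alkoxide of 15 (NaH, 1 equiv, THF) is silylated with t-BuMe2SiCl to the mono silyl ether F4. CBr4/PPh3 in CH2Cl2 at −20 °C gives the allylic bromide F5, which is quaternised in the same pot by more PPh3 to the silyloxy phosphonium bromide F6, with no acid present. Wittig reaction of F6 with 4 under the 1,2-epoxybutane conditions gives the silyl ether of the target F7, and Bu4NF in THF gives 19.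

Step 7 puts a basic ylide next to an enolisable aldehyde on C6 (risk of epimerisation to the 6-epimer or of double-bond migration into conjugation). The fallback sets out from 3 and 15 and comes back at 19, with the polarity reversed so that no aldehyde sits on C6. LiAlH4 reduces 3 to the ring diol F8. Mitsunobu reaction of its primary hydroxyl with 1-phenyl-1H-tetrazole-5-thiol (PPh3, diisopropyl azodicarboxylate) gives the sulfide F9, and H2O2 with (NH4)6Mo7O24 gives the sulfone F10. MnO2 in limited amount oxidises one end of 15 to the C20 hydroxy aldehyde F11. Julia–Kocienski olefination of F11 with F10 (KN(SiMe3)2, 3 equiv, THF, −70 °C) forms the E C7=C8 bond and gives 19.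

**Further compounds**
F1 | step 1 | racemic 5,8,8-trimethyl-2-oxabicyclo[2.2.2]oct-5-en-3-one (racemate of 3) | CC1=CC2CC(C)(C)C1C(=O)O2
F2 | step 1 | racemic 5,8,8-trimethyl-2-oxabicyclo[2.2.2]oct-5-en-3-ol (racemate of 4) | CC1=CC2CC(C)(C)C1C(O)O2
F3 | step 1 | (1R,4S)-5,8,8-trimethyl-2-oxabicyclo[2.2.2]oct-5-en-3-yl acetate | CC1=C[C@H]2CC(C)(C)[C@@H]1C(OC(C)=O)O2
F4 | step 6 | (2E,4E,6E,8E,10E,12E,14E)-16-{[tert-butyl(dimethyl)silyl]oxy}-2,6,11,15-tetramethylhexadeca-2,4,6,8,10,12,14-heptaen-1-ol | OC/C(C)=C/C=C/C(C)=C/C=C/C=C(C)/C=C/C=C(\C)CO[Si](C)(C)C(C)(C)C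
F5 | step 6 | {[(2E,4E,6E,8E,10E,12E,14E)-16-bromo-2,6,11,15-tetramethylhexadeca-2,4,6,8,10,12,14-heptaen-1-yl]oxy}(tert-butyl)dimethylsilane | BrC/C(C)=C/C=C/C(C)=C/C=C/C=C(C)/C=C/C=C(\C)CO[Si](C)(C)C(C)(C)C
F6 | step 6 | [(2E,4E,6E,8E,10E,12E,14E)-16-{[tert-butyl(dimethyl)silyl]oxy}-2,6,11,15-tetramethylhexadeca-2,4,6,8,10,12,14-heptaen-1-yl]triphenylphosphonium bromide | CC(C)(C)[Si](C)(C)OC/C(C)=C/C=C/C(C)=C/C=C/C=C(C)/C=C/C=C(\C)C[P+](c1ccccc1)(c1ccccc1)c1ccccc1.[Br-]
F7 | step 6 | tert-butyldimethylsilyl ether of 19 at the primary hydroxyl: (1S,4R)-4-[(1E,3E,5E,7E,9E,11E,13E,15E)-17-{[tert-butyl(dimethyl)silyl]oxy}-3,7,12,16-tetramethylheptadeca-1,3,5,7,9,11,13,15-octaen-1-yl]-3,5,5-trimethylcyclohex-2-en-1-ol | CC1=C[C@@H](O)CC(C)(C)[C@H]1/C=C/C(C)=C/C=C/C(C)=C/C=C/C=C(C)/C=C/C=C(\C)CO[Si](C)(C)C(C)(C)C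
F8 | step 7 | (1S,4R)-4-(hydroxymethyl)-3,5,5-trimethylcyclohex-2-en-1-ol | CC1=C[C@@H](O)CC(C)(C)[C@H]1CO
F9 | step 7 | (1S,4R)-3,5,5-trimethyl-4-{[(1-phenyl-1H-tetrazol-5-yl)sulfanyl]methyl}cyclohex-2-en-1-ol | CC1=C[C@@H](O)CC(C)(C)[C@H]1CSc1nnnn1-c1ccccc1
F10 | step 7 | (1S,4R)-3,5,5-trimethyl-4-{[(1-phenyl-1H-tetrazol-5-yl)sulfonyl]methyl}cyclohex-2-en-1-ol | CC1=C[C@@H](O)CC(C)(C)[C@H]1CS(=O)(=O)c1nnnn1-c1ccccc1
F11 | step 7 | (2E,4E,6E,8E,10E,12E,14E)-16-hydroxy-2,6,11,15-tetramethylhexadeca-2,4,6,8,10,12,14-heptaenal | O=C/C(C)=C/C=C/C(C)=C/C=C/C=C(C)/C=C/C=C(\C)CO
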